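**Assumptions.** Commercial (R)-2-methylglycidol of high ee counts as a starting material. If not, add one step: Sharpless epoxidation of methallyl alcohol with D-(−)-DIPT.

**Locants.** C1 = lactone C=O, C2 = CH2, C3 = ring-fusion OCH, C4 = ring-fusion C(CH3)O, C5 = ring CH2, C6 = C(CH3)(chain), C7–C18 = (CH2)12, then the aryl group. The target is (3S,4S,6S). The rings are cis-fused. The C6 chain is cis to C4–CH3 and C3–H, and C6–CH3 is cis to the lactone oxygen.

## Retrosynthetic overview
1. The lactone is the last ring formed. I cut the C2–C3 carbon–carbon bond: Rh(II)-carbenoid 1,5 C–H insertion of a tertiary diazoacetate into the unfunctionalised OCH2 of a simple THF. C4 dictates C3.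
2. For the THF-3-ol, I cut C6–CH3: AlMe3 transfers methyl to a cyclic C6 oxocarbenium ion, and the C4 oxygen directs the face. C4 dictates C6.
3. The THF ring is formed first, by Au-catalysed 5-exo-dig cycloketalisation of a 4-yne-1,2-diol.
4. The yne-diol comes from a terminal alkyne (ArMgBr + Br(CH2)11Br + acetylide) and (R)-2-methylglycidol, which is the only source of chirality (C4).
5. This avoids both usual disconnections: Pd(II) alkoxycarbonylation–lactonisation of an ene-diol, and oxa-Michael/lactonisation of an enoate or butenolide.

## Route

**Step 1**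
Reactants: 1, 1-(benzyloxy)-4-bromobenzene; 2, 1,11-dibromoundecane
Product: 3, 1-(benzyloxy)-4-(11-bromoundecyl)benzene
Conditions: 1, Mg, THF, reflux; then add to 2 (3 equiv), Li2CuCl4 (3 mol %), THF, 0 °C → rt
Reagents that add atoms: none
Why: Kochi-type Cu-catalysed aryl Grignard/primary alkyl bromide cross-coupling, where excess 2 (recoverable) keeps it at mono-substitution, the benzyl ether is inert, and no stereocentre is involved.

**Step 2**
Reactants: 3; 4, lithium acetylide–ethylenediamine complex
Product: 5, 1-(benzyloxy)-4-(tridec-12-yn-1-yl)benzene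
Conditions: 4 (1.5 equiv), DMSO, 0 °C → rt
Reagents that add atoms: 4, lithium acetylide, [Li]C#C
Why: SN2 alkylation of acetylide at a primary bromide in a dipolar aprotic solvent completes the C6–C18 chain and leaves the benzyl ether untouched.

**Step 3**
Reactants: 6, (R)-2-methylglycidol, [(2R)-2-methyloxiran-2-yl]methanol
Product: 7, triethyl{[(2S)-2-methyloxiran-2-yl]methoxy}silane
Conditions: TESCl, imidazole, CH2Cl2, 0 °C
Reagents that add atoms: chlorotriethylsilane, CC[Si](Cl)(CC)CC
Why: Standard silylation masks the only acidic proton before the organolithium step; the quaternary centre (future C4) is untouched, and the R→S change is only a CIP priority switch because CH2OSi now outranks the ring CH2.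

**Step 4**
Reactants: 5; 7
Product: 8, (2S)-16-[4-(benzyloxy)phenyl]-2-methylhexadec-4-yne-1,2-diol
Conditions: 5, n-BuLi, THF, −78 °C; BF3·OEt2; then 7, −78 °C; work-up 1 M HCl/MeOH, rt
Reagents that add atoms: none
Why: Yamaguchi–Hirao alkynylation opens the BF3-activated 2,2-disubstituted epoxide by SN2 at its unsubstituted CH2 (future C5), so the C4–O bond and C4 configuration are retained; the primary TES ether is cleaved in the acidic methanol work-up while the alkyne, tertiary alcohol and benzyl ether survive.

**Step 5**
Reactants: 8
Product: 9, (3S,5RS)-5-{12-[4-(benzyloxy)phenyl]dodecyl}-5-methoxy-3-methyloxolan-3-ol (methyl ketal, anomer mixture at C6)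
Conditions: AuCl (2 mol %), MeOH, rt, 30 min; Et3N quench, filtration through basic alumina
Reagents that add atoms: methanol, CO
Why: Gold π-acid catalysis drives 5-exo-dig hydroalkoxylation by the unhindered primary OH (expected to be faster than 5-endo attack by the tertiary OH or 6-endo closure) to give an exocyclic enol ether that adds MeOH through its oxocarbenium ion; this closes the THF ring, and the C6 anomer ratio is irrelevant because C6 is re-ionised in step 6.

**Step 6**
Reactants: 9
Product: 10, (3S,5S)-5-{12-[4-(benzyloxy)phenyl]dodecyl}-3,5-dimethyloxolan-3-ol (3-OH cis to 5-CH3; 3-CH3 cis to the chain)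
Conditions: AlMe3 (5 equiv), CH2Cl2, −78 → 0 °C; Rochelle salt work-up
Reagents that add atoms: trimethylaluminium, C[Al](C)C
Why: This is ketal ionisation followed by methyl transfer from aluminium, the reaction type used to install angular methyls in polyether synthesis: C4–OH becomes C4–O–AlMe2, excess AlMe3 strips methoxide, and in the envelope oxocarbenium ion the C4 oxygen lies pseudoaxial and C4–CH3 pseudoequatorial, so inside attack (Woerpel model), reinforced by delivery from the neighbouring aluminium alkoxide, should place the new C6–CH3 cis to C4–O, giving (6S).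

**Step 7**
Reactants: 10
Product: 11, (3S,5S)-5-{12-[4-(benzyloxy)phenyl]dodecyl}-3,5-dimethyloxolan-3-yl bromoacetate
Conditions: BrCH2COBr, PhNMe2, CH2Cl2, 0 °C → rt
Reagents that add atoms: bromoacetyl bromide, BrCC(Br)=O
Why: Acylation of a tertiary alcohol with a very reactive acyl bromide and a weakly nucleophilic base is the reaction used to make tert-butyl bromoacetate, and the C4–O bond is not broken, so configuration is retained.

**Step 8**
Reactants: 11
Product: 12, (3S,5S)-5-{12-[4-(benzyloxy)phenyl]dodecyl}-3,5-dimethyloxolan-3-yl diazoacetate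
Conditions: TsNHNHTs (2 equiv), DBU (5 equiv), THF, 0 °C
Reagents that add atoms: N,N′-ditosylhydrazine, Cc1ccc(cc1)S(=O)(=O)NNS(=O)(=O)c1ccc(C)cc1
Why: In the Fukuyama diazoacetate synthesis, SN2 N-alkylation of the hydrazine is followed by DBU-induced loss of two sulfinates, which is mild enough for the tertiary ester and the ethers and touches no stereocentre.

**Step 9 (key step)**
Reactants: 12
Product: 13, O-benzyl plakortone N, (3aS,5S,6aS)-5-{12-[4-(benzyloxy)phenyl]dodecyl}-5,6a-dimethyltetrahydrofuro[3,2-b]furan-2(3H)-one
Conditions: Rh2(cap)4 (1 mol %), CH2Cl2, reflux, syringe-pump addition of 12 over 10 h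
Reagents that add atoms: none
Why: This is a Rh(II)-carbenoid intramolecular 1,5 C–H insertion (Doyle/Taber-type γ-lactone synthesis): the electron-rich carboxamidate catalyst should favour the ether-activated C3–H over the hindered C5–H next to quaternary C6 and over CH3 (C4 has no H, so no β-lactone can form), only the C3–H cis to the ester oxygen is within reach, and insertion occurs with retention, so the C2–C3 bond, the cis ring fusion and (3S) are set directly by C4.

**Step 10**
Reactants: 13
Product: 14, plakortone N
Conditions: H2 (1 atm), 10 % Pd/C, EtOAc, rt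
Reagents that add atoms: none
Why: Hydrogenolysis cleaves the aryl benzyl ether, while the lactone, the non-benzylic ethers and all three stereocentres are inert.

## Compound list
| No. | Name | SMILES | Role |
|---|---|---|---|
| 1 | 1-(benzyloxy)-4-bromobenzene | Brc1ccc(OCc2ccccc2)cc1 | starting material |
| 2 | 1,11-dibromoundecane | BrCCCCCCCCCCCBr | starting material |
| 3 | 1-(benzyloxy)-4-(11-bromoundecyl)benzene | BrCCCCCCCCCCCc1ccc(OCc2ccccc2)cc1 | intermediate |
| 4 | lithium acetylide–ethylenediamine | [Li]C#C.NCCN | starting material |
| 5 | 1-(benzyloxy)-4-(tridec-12-yn-1-yl)benzene | C#CCCCCCCCCCCCc1ccc(OCc2ccccc2)cc1 | intermediate |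
| 6 | (R)-2-methylglycidol | C[C@@]1(CO)CO1 | starting material |
| 7 | (S)-TES ether of 6 | C[C@@]1(CO[Si](CC)(CC)CC)CO1 | intermediate |
| 8 | (2S)-yne-1,2-diol | C[C@@](O)(CO)CC#CCCCCCCCCCCCc1ccc(OCc2ccccc2)cc1 | intermediate |
| 9 | methyl ketal (C6 anomers) | COC1(CCCCCCCCCCCCc2ccc(OCc3ccccc3)cc2)C[C@](C)(O)CO1 | intermediate |
| 10 | (3S,5S)-THF-3-ol | C[C@]1(CCCCCCCCCCCCc2ccc(OCc3ccccc3)cc2)C[C@](C)(O)CO1 | intermediate |
| 11 | bromoacetate | C[C@]1(CCCCCCCCCCCCc2ccc(OCc3ccccc3)cc2)C[C@](C)(OC(=O)CBr)CO1 | intermediate |
| 12 | diazoacetate | C[C@]1(CCCCCCCCCCCCc2ccc(OCc3ccccc3)cc2)C[C@](C)(OC(=O)C=[N+]=[N-])CO1 | intermediate |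
| 13 | O-benzyl plakortone N | C[C@]1(CCCCCCCCCCCCc2ccc(OCc3ccccc3)cc2)C[C@]2(C)OC(=O)C[C@@H]2O1 | intermediate |
| 14 | plakortone N | C[C@]1(CCCCCCCCCCCCc2ccc(O)cc2)C[C@]2(C)OC(=O)C[C@@H]2O1 | target |

## Step count
Total steps: 10. Longest linear sequence: 9 (steps 1, 2, 4–10).

## Three steps most likely to fail
1. **Step 9, C–H insertion.**
   - Risks: formation of an oxonium ylide at the ring oxygen followed by Stevens shift, insertion at C5–H, and carbene dimerisation.
   - Fallback: drop C–H functionalisation and carry C1–C2 from the start as an allyl group on C3.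
     - Use the epoxy alcohol from Sharpless kinetic resolution of 2-methylhexa-1,5-dien-3-ol, with Mitsunobu correction of C3 if needed.
     - Run the same alkynylation, ketalisation and methylation.
     - Cleave the alkene to the acid (OsO4/NaIO4, then Pinnick) and lactonise onto C4–OH.
2. **Step 6, AlMe3 methylation.**
   - Risks: proton loss from the oxocarbenium ion followed by loss of the C4 oxygen to give the 2-alkyl-4-methylfuran, endocyclic ketal cleavage, and eroded facial selectivity.
   - Fallback: swap the roles and work in the open chain.
     - Open 7 with 2-lithio-2-methyl-1,3-dithiane and unmask the methyl ketone.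
     - Add ArO-protected Ar(CH2)12MgBr under 1,3-chelation control. With C4–CH3 axial in the chelate, attack anti to it gives the required syn (pseudo-meso) 4,6-diol.
     - Close the THF by activating the primary C3–OH and displacing it with C6–O, so no cation forms at C6.
3. **Step 5, Au cycloketalisation.**
   - Risks: competing 5-endo or 6-endo attack at C7, and acid-triggered aromatisation to the furan.
   - Fallback: use umpolung instead of alkyne π-activation.
     - Alkylate 1,3-dithiane with Ar(CH2)12Br.
     - Lithiate and open 7.
     - Remove the dithiane oxidatively in buffered MeOH, which places the carbonyl/ketal carbon unambiguously at C6.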